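**Retrosynthetic overview**
- The target is a 1,2-dioxane (O1, O2, C3–C6) whose C3 methyl peroxyketal has OMe cis to the C6 CH2CO2H arm. In the chair, OMe is axial (anomeric to O2) and both the C16 chain at C3 and the arm at C6 are equatorial, so C3 can be set by equilibration once C6 is fixed.
- Key disconnection: O2–C3 and C3–OMe, by acid/methanol cycloperoxyketalisation of a masked (S)-hydroperoxide onto the C3 carbonyl carbon. This closes the only ring, and it is the last skeletal event.
- C6–O1 comes from SN2 inversion of an (R)-mesylate by a ketal-protected hydroperoxide. The C3 ketone is carried as a 1,3-dioxolane through this basic step, because the enolate of a gamma-sulfonyloxy ketone would close to a cyclopropyl ketone; the carbonyl is unmasked in the flask of the key step.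
- C4–C5 comes from a hydrazone aza-enolate opening an (S)-epoxide, and the enyne from a Sonogashira coupling of a Takai vinyl iodide. The acid is carried as a silyloxyethyl arm (an ester would eliminate the beta-sulfonate) and oxidised at the end.

Key step: step 15

Remark: the gamma-hydroxy ketone of step 10 is assumed to react through its open-chain form, with which its five-membered lactol equilibrates; 2-methoxyprop-2-yl hydroperoxide is not a stock reagent and is made in step 13. Ring numbering throughout: O1, O2, C3 (ketal carbon), C4, C5, C6 (carbinol carbon).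

**Route**

Step 1
Reactants: 1 dec-9-en-1-ol
Product: 2 dec-9-enal
Conditions: TEMPO (cat.), PhI(OAc)2, CH2Cl2, rt
Reagents that add atoms: none
Why: TEMPO/PhI(OAc)2 (oxoammonium) oxidation takes a primary alcohol to the aldehyde without over-oxidation and does not touch the terminal alkene.

Step 2
Reactants: 2 dec-9-enal
Product: 3 (1E)-1-iodoundeca-1,10-diene
Conditions: CrCl2 (6 equiv), CHI3 (2 equiv), THF, 0 °C → rt
Reagents that add atoms: iodoform, IC(I)I
Why: Takai olefination: the geminal dichromium carbenoid formed from CHI3 and CrCl2 adds to the aldehyde and eliminates through an anti-periplanar beta-oxido chromium arrangement, which should favour the (E)-vinyl iodide, while the remote terminal alkene is inert.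

Step 3
Reactants: 4 hex-5-ynoic acid
Product: 6 N-methoxy-N-methylhex-5-ynamide, via acyl imidazole 5 (not isolated)
Conditions: CDI, CH2Cl2, rt; then MeNHOMe·HCl, rt
Reagents that add atoms: N,O-dimethylhydroxylamine hydrochloride, CNOC.Cl
Why: Amide coupling through the acyl imidazole (CDI activation) gives the Weinreb amide under near-neutral conditions that leave the terminal alkyne alone.

Step 4
Reactants: 6 N-methoxy-N-methylhex-5-ynamide
Product: 7 hept-6-yn-2-one
Conditions: MeMgBr (2.2 equiv), THF, 0 °C; aq. HCl (1 M)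
Reagents that add atoms: methylmagnesium bromide, C[Mg]Br
Why: Weinreb ketone synthesis: the magnesium-chelated tetrahedral adduct resists a second addition and collapses to the methyl ketone only on acidic work-up, the excess Grignard reagent covering any deprotonation of the alkyne C–H.

Step 5
Reactants: 3 (1E)-1-iodoundeca-1,10-diene; 7 hept-6-yn-2-one
Product: 8 (8E)-octadeca-8,17-dien-6-yn-2-one
Conditions: Pd(PPh3)2Cl2 (cat.), CuI (cat.), Et3N, THF, rt, degassed
Reagents that add atoms: none
Why: Sonogashira coupling (oxidative addition of zerovalent palladium into the vinyl C–I bond, copper acetylide transmetalation, reductive elimination) joins the sp and sp2 carbons with retention of the E geometry and tolerates the ketone and the terminal alkene.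

Step 6
Reactants: 8 (8E)-octadeca-8,17-dien-6-yn-2-one
Product: 9 (8E)-octadeca-8,17-dien-6-yn-2-one N,N-dimethylhydrazone
Conditions: Me2NNH2, AcOH (cat.), EtOH, 60 °C
Reagents that add atoms: 1,1-dimethylhydrazine, CN(C)N
Why: Condensation to the N,N-dimethylhydrazone converts the methyl ketone into the precursor of a regiodefined aza-enolate for the Corey–Enders alkylation.

Step 7
Reactants: 10 but-3-en-1-ol
Product: 11 (but-3-en-1-yloxy)(tert-butyl)diphenylsilane
Conditions: TBDPSCl, imidazole, CH2Cl2, rt
Reagents that add atoms: tert-butyldiphenylsilyl chloride, CC(C)(C)[Si](Cl)(c1ccccc1)c1ccccc1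
Why: Imidazole-promoted silylation gives a silyl ether that is stable to base and to mild acid and lasts until step 16.

Step 8
Reactants: 11 (but-3-en-1-yloxy)(tert-butyl)diphenylsilane
Product: 12 racemic tert-butyl[2-(oxiran-2-yl)ethoxy]diphenylsilane
Conditions: mCPBA, NaHCO3, CH2Cl2, 0 °C → rt
Reagents that add atoms: 3-chloroperoxybenzoic acid, O=C(OO)c1cccc(Cl)c1
Why: Prilezhaev epoxidation of the only alkene gives the racemic terminal epoxide.

Step 9
Reactants: 12 racemic tert-butyl[2-(oxiran-2-yl)ethoxy]diphenylsilane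
Product: 13 (S)-tert-butyl[2-(oxiran-2-yl)ethoxy]diphenylsilane
Conditions: (S,S)-(salen)Co(OAc) (cat.; salen = N,N'-bis(3,5-di-tert-butylsalicylidene)cyclohexane-1,2-diamine dianion, trivalent cobalt), H2O (0.55 equiv), THF, 0 °C → rt
Reagents that add atoms: none
Why: Jacobsen hydrolytic kinetic resolution: this catalyst enantiomer hydrates the (R)-epoxide much faster, so the (S)-epoxide should remain in high enantiomeric purity and fixes the carbon that becomes C6, the diol being removed by chromatography.

Step 10
Reactants: 9 (8E)-octadeca-8,17-dien-6-yn-2-one N,N-dimethylhydrazone; 13 (S)-tert-butyl[2-(oxiran-2-yl)ethoxy]diphenylsilane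
Product: 15 (3R,12E)-1-(tert-butyldiphenylsilyloxy)-3-hydroxydocosa-12,21-dien-10-yn-6-one, via hydroxy hydrazone 14 (not isolated)
Conditions: LiN(i-Pr)2, THF, −78 → 0 °C; 13, 0 °C → rt; H2O; then sat. aq. (CO2H)2, Et2O, rt
Reagents that add atoms: water, O
Why: Corey–Enders hydrazone alkylation: LiN(i-Pr)2 deprotonates the methyl group (the less substituted side), the aza-enolate opens the epoxide at its CH2 terminus by SN2 (forming C4–C5) without touching the C–O bond of the stereocentre, which keeps its arrangement in space and is named (R) only because the CIP priorities change, and mild oxalic acid hydrolysis returns the ketone without harming the silyl ether.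

Step 11
Reactants: 15 (3R,12E)-1-(tert-butyldiphenylsilyloxy)-3-hydroxydocosa-12,21-dien-10-yn-6-one
Product: 16 (3R,12E)-1-(tert-butyldiphenylsilyloxy)-6-oxodocosa-12,21-dien-10-yn-3-yl methanesulfonate
Conditions: MsCl, Et3N, CH2Cl2, −10 °C; used without delay
Reagents that add atoms: methanesulfonyl chloride, CS(=O)(=O)Cl
Why: Sulfonylation (mesylation through sulfene) activates the C6 oxygen with retention, since no bond to carbon is broken, and the amine base is too weak to enolise the ketone.

Step 12
Reactants: 16 (3R,12E)-1-(tert-butyldiphenylsilyloxy)-6-oxodocosa-12,21-dien-10-yn-3-yl methanesulfonate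
Product: 17 2-[(3R)-5-(tert-butyldiphenylsilyloxy)-3-(methanesulfonyloxy)pentyl]-2-[(6E)-hexadeca-6,15-dien-4-yn-1-yl]-1,3-dioxolane
Conditions: TMSOCH2CH2OTMS, TMSOTf (cat.), CH2Cl2, −78 → −20 °C; pyridine
Reagents that add atoms: 1,2-bis(trimethylsilyloxy)ethane, C[Si](C)(C)OCCO[Si](C)(C)C
Why: Noyori ketalisation (silyl triflate-catalysed exchange with the bis-silyl ether of ethylene glycol) masks the ketone at low temperature, where the secondary mesylate and the silyl ether are untouched, so that no enolate can attack C6 in the basic step that follows.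

Step 13
Reactants: 18 2,3-dimethylbut-2-ene; 19 methanol
Product: 20 2-methoxyprop-2-yl hydroperoxide
Conditions: O3, MeOH/CH2Cl2, −78 °C; N2 purge; used as a solution
Reagents that add atoms: ozone, [O-][O+]=O
Why: Ozonolysis in methanol: the Criegee carbonyl oxide from the tetrasubstituted alkene is trapped by methanol to give the alpha-methoxy hydroperoxide, with acetone as the only co-product.

Step 14
Reactants: 17 2-[(3R)-5-(tert-butyldiphenylsilyloxy)-3-(methanesulfonyloxy)pentyl]-2-[(6E)-hexadeca-6,15-dien-4-yn-1-yl]-1,3-dioxolane; 20 2-methoxyprop-2-yl hydroperoxide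
Product: 21 2-[(3S)-5-(tert-butyldiphenylsilyloxy)-3-(2-methoxyprop-2-ylperoxy)pentyl]-2-[(6E)-hexadeca-6,15-dien-4-yn-1-yl]-1,3-dioxolane
Conditions: CsOH·H2O, 20 (excess), DMF, 0 °C → rt
Reagents that add atoms: none
Why: SN2 displacement of the secondary mesylate by the cesium salt of the hydroperoxide (an alpha-effect nucleophile) in a dipolar aprotic solvent proceeds with inversion, turning (R)-C6–O into (S)-C6–OO, while the ketal excludes enolate cyclopropanation and the low temperature limits E2 and base-induced Kornblum–DeLaMare fragmentation.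

Step 15
Reactants: 21 2-[(3S)-5-(tert-butyldiphenylsilyloxy)-3-(2-methoxyprop-2-ylperoxy)pentyl]-2-[(6E)-hexadeca-6,15-dien-4-yn-1-yl]-1,3-dioxolane; 19 methanol
Product: 23 (3R,6S)-6-[2-(tert-butyldiphenylsilyloxy)ethyl]-3-[(6E)-hexadeca-6,15-dien-4-yn-1-yl]-3-methoxy-1,2-dioxane, via free hydroperoxide 22 (not isolated)
Conditions: TsOH·H2O (cat.), MeOH, rt; Et3N quench
Reagents that add atoms: none
Why: Acidic methanol first methanolyses the 2-methoxyprop-2-yl peroxyketal to the free (S)-hydroperoxide 22 and then opens the dioxolane to an oxocarbenium ion at C3 (ketone, hemiketal and dimethyl ketal lie in the same equilibrium), which the hydroperoxide captures four atoms away; ionisation of the resulting peroxyketal to the ring peroxycarbenium ion and capture by solvent methanol then places OMe on C3, so that O2–C3 and C3–OMe are both made here. The closest known reaction type is the acid-catalysed cyclisation of gamma-hydroperoxy ketones or their ketals in alcohols to 3-alkoxy-1,2-dioxanes, combined with ordinary acid transketalisation. The 1,2-dioxane closes by 6-exo-trig attack of the terminal peroxide oxygen on the C3 oxocarbenium carbon. The new stereocentre C3 is set under thermodynamic control from C6: every step is reversible, and the chair with axial OMe (anomeric stabilisation by O2) and equatorial C3 chain and C6 arm, which is the (3R,6S) isomer with OMe cis to the arm, should be the lowest-energy member, because the C3 epimer must give up either the anomeric effect or an equatorial carbon substituent. The step needs chemoselectivity for ketal and peroxyketal exchange over silyl ether cleavage and for ring closure over simple dimethyl ketal formation; the tert-butyldiphenylsilyl ether is inert to catalytic TsOH in methanol at rt, the six-membered peroxyketal is the thermodynamic sink, and the large excess of methanol displaces any 2-hydroxyethoxy group left on C3. C6 keeps its configuration because no bond to it is broken.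

Step 16
Reactants: 23 (3R,6S)-6-[2-(tert-butyldiphenylsilyloxy)ethyl]-3-[(6E)-hexadeca-6,15-dien-4-yn-1-yl]-3-methoxy-1,2-dioxane
Product: 24 2-[(3R,6S)-3-[(6E)-hexadeca-6,15-dien-4-yn-1-yl]-3-methoxy-1,2-dioxan-6-yl]ethanol
Conditions: Bu4NF, AcOH (1:1), THF, 0 °C → rt
Reagents that add atoms: none
Why: Fluoride desilylation buffered with acetic acid frees the primary alcohol while keeping the medium non-basic, which protects the secondary peroxide from Kornblum–DeLaMare fragmentation and leaves the peroxyketal intact.

Step 17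
Reactants: 24 2-[(3R,6S)-3-[(6E)-hexadeca-6,15-dien-4-yn-1-yl]-3-methoxy-1,2-dioxan-6-yl]ethanol
Product: 25 2-[(3R,6S)-3-[(6E)-hexadeca-6,15-dien-4-yn-1-yl]-3-methoxy-1,2-dioxan-6-yl]acetaldehyde
Conditions: TEMPO (cat.), PhI(OAc)2, CH2Cl2, rt; used crude
Reagents that add atoms: none
Why: TEMPO/PhI(OAc)2 oxoammonium oxidation gives the aldehyde under non-basic conditions, so the beta-peroxy aldehyde is not exposed to base that would trigger beta-elimination, and the peroxide, enyne and terminal alkene are not oxidised.

Step 18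
Reactants: 25 2-[(3R,6S)-3-[(6E)-hexadeca-6,15-dien-4-yn-1-yl]-3-methoxy-1,2-dioxan-6-yl]acetaldehyde
Product: 26 2-[(3R,6S)-3-[(6E)-hexadeca-6,15-dien-4-yn-1-yl]-3-methoxy-1,2-dioxan-6-yl]acetic acid (CNP0125368.1)
Conditions: NaClO2, NaH2PO4, 2-methylbut-2-ene, t-BuOH/H2O, 0 °C → rt
Reagents that add atoms: sodium chlorite, [Na+].[O-]Cl=O
Why: Pinnick (Lindgren) oxidation with chlorous acid at buffered, weakly acidic pH converts the aldehyde to the acid, 2-methylbut-2-ene scavenging the hypochlorous acid that would otherwise attack the alkenes and the alkyne.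

**Compound list**
1 | dec-9-en-1-ol | C=CCCCCCCCCO | starting material
2 | dec-9-enal | C=CCCCCCCCC=O | intermediate
3 | (1E)-1-iodoundeca-1,10-diene | C=CCCCCCCC/C=C/I | intermediate
4 | hex-5-ynoic acid | C#CCCCC(=O)O | starting material
5 | 1-(hex-5-ynoyl)imidazole (acyl imidazole, not isolated) | C#CCCCC(=O)n1ccnc1 | intermediate
6 | N-methoxy-N-methylhex-5-ynamide | C#CCCCC(=O)N(C)OC | intermediate
7 | hept-6-yn-2-one | C#CCCCC(C)=O | intermediate
8 | (8E)-octadeca-8,17-dien-6-yn-2-one | C=CCCCCCCC/C=C/C#CCCCC(C)=O | intermediate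
9 | (8E)-octadeca-8,17-dien-6-yn-2-one N,N-dimethylhydrazone | C=CCCCCCCC/C=C/C#CCCCC(C)=NN(C)C | intermediate
10 | but-3-en-1-ol | C=CCCO | starting material
11 | (but-3-en-1-yloxy)(tert-butyl)diphenylsilane | C=CCCO[Si](c1ccccc1)(c1ccccc1)C(C)(C)C | intermediate
12 | racemic tert-butyl[2-(oxiran-2-yl)ethoxy]diphenylsilane | CC(C)(C)[Si](c1ccccc1)(c1ccccc1)OCCC1CO1 | intermediate
13 | (S)-tert-butyl[2-(oxiran-2-yl)ethoxy]diphenylsilane | CC(C)(C)[Si](c1ccccc1)(c1ccccc1)OCC[C@H]1CO1 | intermediate
14 | (3R,12E)-1-(tert-butyldiphenylsilyloxy)-3-hydroxydocosa-12,21-dien-10-yn-6-one N,N-dimethylhydrazone (not isolated) | C=CCCCCCCC/C=C/C#CCCCC(CC[C@H](CCO[Si](c1ccccc1)(c1ccccc1)C(C)(C)C)O)=NN(C)C | intermediate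
15 | (3R,12E)-1-(tert-butyldiphenylsilyloxy)-3-hydroxydocosa-12,21-dien-10-yn-6-one | C=CCCCCCCC/C=C/C#CCCCC(=O)CC[C@H](CCO[Si](c1ccccc1)(c1ccccc1)C(C)(C)C)O | intermediate
16 | (3R,12E)-1-(tert-butyldiphenylsilyloxy)-6-oxodocosa-12,21-dien-10-yn-3-yl methanesulfonate | C=CCCCCCCC/C=C/C#CCCCC(=O)CC[C@H](CCO[Si](c1ccccc1)(c1ccccc1)C(C)(C)C)OS(C)(=O)=O | intermediate
17 | 2-[(3R)-5-(tert-butyldiphenylsilyloxy)-3-(methanesulfonyloxy)pentyl]-2-[(6E)-hexadeca-6,15-dien-4-yn-1-yl]-1,3-dioxolane | C=CCCCCCCC/C=C/C#CCCCC1(OCCO1)CC[C@H](CCO[Si](c2ccccc2)(c2ccccc2)C(C)(C)C)OS(C)(=O)=O | intermediate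
18 | 2,3-dimethylbut-2-ene | CC(C)=C(C)C | starting material
19 | methanol | CO | starting material
20 | 2-methoxyprop-2-yl hydroperoxide | COC(C)(C)OO | intermediate
21 | 2-[(3S)-5-(tert-butyldiphenylsilyloxy)-3-(2-methoxyprop-2-ylperoxy)pentyl]-2-[(6E)-hexadeca-6,15-dien-4-yn-1-yl]-1,3-dioxolane (key-step precursor) | C=CCCCCCCC/C=C/C#CCCCC1(OCCO1)CC[C@@H](CCO[Si](c2ccccc2)(c2ccccc2)C(C)(C)C)OOC(C)(C)OC | intermediate
22 | 2-[(3S)-5-(tert-butyldiphenylsilyloxy)-3-hydroperoxypentyl]-2-[(6E)-hexadeca-6,15-dien-4-yn-1-yl]-1,3-dioxolane (not isolated) | C=CCCCCCCC/C=C/C#CCCCC1(OCCO1)CC[C@@H](CCO[Si](c2ccccc2)(c2ccccc2)C(C)(C)C)OO | intermediate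
23 | (3R,6S)-6-[2-(tert-butyldiphenylsilyloxy)ethyl]-3-[(6E)-hexadeca-6,15-dien-4-yn-1-yl]-3-methoxy-1,2-dioxane (key-step product) | C=CCCCCCCC/C=C/C#CCCC[C@]1(OC)CC[C@@H](CCO[Si](c2ccccc2)(c2ccccc2)C(C)(C)C)OO1 | intermediate
24 | 2-[(3R,6S)-3-[(6E)-hexadeca-6,15-dien-4-yn-1-yl]-3-methoxy-1,2-dioxan-6-yl]ethanol | C=CCCCCCCC/C=C/C#CCCC[C@]1(OC)CC[C@@H](CCO)OO1 | intermediate
25 | 2-[(3R,6S)-3-[(6E)-hexadeca-6,15-dien-4-yn-1-yl]-3-methoxy-1,2-dioxan-6-yl]acetaldehyde | C=CCCCCCCC/C=C/C#CCCC[C@]1(OC)CC[C@@H](CC=O)OO1 | intermediate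
26 | 2-[(3R,6S)-3-[(6E)-hexadeca-6,15-dien-4-yn-1-yl]-3-methoxy-1,2-dioxan-6-yl]acetic acid (CNP0125368.1) | C=CCCCCCCC/C=C/C#CCCC[C@]1(OC)CC[C@@H](CC(=O)O)OO1 | target

**Step count**
Total: 18 steps. Longest linear sequence: 12 steps (1, 2, 5, 6, 10, 11, 12, 14, 15, 16, 17, 18).

**Steps most likely to fail, with fallbacks**

1. Step 14. E2 elimination of the secondary mesylate and base-induced fragmentation of the newly formed secondary peroxide may outrun the intermolecular substitution. The fallback makes the C6–O1 bond intramolecularly and sets out from 16. Ketone 16 would be converted with HC(OMe)3, MeOH and pyridinium tosylate into the dimethyl ketal mesylate F1. Acid-catalysed exchange of one methoxy group with ethereal H2O2 (camphorsulfonic acid cat., 0 °C) would give the hydroperoxy methyl ketal mesylate F2 as a C3 epimer mixture. KOt-Bu with 18-crown-6 in THF at 0 °C should then close the 1,2-dioxane by 6-exo-tet displacement of the mesylate with inversion at C6. This comes back to the route at 23; the C3 epimers should converge on 23 under the TsOH/MeOH conditions of step 15, or are separated.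

2. Step 15. Methanolysis of the dioxolane may be slow relative to acid-induced decomposition of the free hydroperoxide, exchange of the 2-hydroxyethoxy group may be incomplete, or the equilibrium may leave some C3 epimer (its alternative chair with axial OMe and axial arm costs only one syn-axial contact). A residual C3 epimer would be separated and resubmitted to the same conditions. The fallback divides the operation in two and sets out from 21. Aqueous unmasking (TsOH cat., acetone/H2O, rt) would remove the peroxide protecting group and the dioxolane hydrolytically and give the cyclic peroxyhemiketal F3, in equilibrium with its open hydroperoxy ketone, which is isolated. Methyl peroxyketal formation under mild anhydrous acid (MeOH, HC(OMe)3, camphorsulfonic acid cat., rt) then has only to ionise the hemiketal hydroxyl, and comes back to the route at 23.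

3. Step 12. Under Lewis acid the carbonyl or ketal oxygen may displace the gamma-mesylate through a five-membered oxonium ion, giving tetrahydrofuran by-products. The fallback installs the leaving group only after the ketal and sets out from 15. Acetylation (Ac2O, pyridine, DMAP) would give the acetoxy ketone F4. Ketalisation (ethylene glycol, pyridinium tosylate, benzene, reflux with water removal) would give the acetoxy dioxolane F5. Methanolysis of the ester (K2CO3, MeOH) would give the hydroxy dioxolane F6, and mesylation (MsCl, Et3N, CH2Cl2, −10 °C) comes back to the route at 17.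

**Further compounds**
F1 | step 14 | (3R,12E)-1-(tert-butyldiphenylsilyloxy)-6,6-dimethoxydocosa-12,21-dien-10-yn-3-yl methanesulfonate | C=CCCCCCCC/C=C/C#CCCCC(OC)(OC)CC[C@H](CCO[Si](c1ccccc1)(c1ccccc1)C(C)(C)C)OS(C)(=O)=O
F2 | step 14 | (3R,12E)-1-(tert-butyldiphenylsilyloxy)-6-hydroperoxy-6-methoxydocosa-12,21-dien-10-yn-3-yl methanesulfonate (C6 epimer mixture of the chain, the future C3) | C=CCCCCCCC/C=C/C#CCCCC(OC)(OO)CC[C@H](CCO[Si](c1ccccc1)(c1ccccc1)C(C)(C)C)OS(C)(=O)=O
F3 | step 15 | (6S)-6-[2-(tert-butyldiphenylsilyloxy)ethyl]-3-[(6E)-hexadeca-6,15-dien-4-yn-1-yl]-1,2-dioxan-3-ol (C3 epimers) | C=CCCCCCCC/C=C/C#CCCCC1(O)CC[C@@H](CCO[Si](c2ccccc2)(c2ccccc2)C(C)(C)C)OO1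
F4 | step 12 | (3R,12E)-1-(tert-butyldiphenylsilyloxy)-6-oxodocosa-12,21-dien-10-yn-3-yl acetate | C=CCCCCCCC/C=C/C#CCCCC(=O)CC[C@H](CCO[Si](c1ccccc1)(c1ccccc1)C(C)(C)C)OC(C)=O
F5 | step 12 | (3R)-1-(tert-butyldiphenylsilyloxy)-5-{2-[(6E)-hexadeca-6,15-dien-4-yn-1-yl]-1,3-dioxolan-2-yl}pentan-3-yl acetate | C=CCCCCCCC/C=C/C#CCCCC1(OCCO1)CC[C@H](CCO[Si](c2ccccc2)(c2ccccc2)C(C)(C)C)OC(C)=O
F6 | step 12 | (3R)-1-(tert-butyldiphenylsilyloxy)-5-{2-[(6E)-hexadeca-6,15-dien-4-yn-1-yl]-1,3-dioxolan-2-yl}pentan-3-ol | C=CCCCCCCC/C=C/C#CCCCC1(OCCO1)CC[C@H](CCO[Si](c2ccccc2)(c2ccccc2)C(C)(C)C)O
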